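(Readings and results are simulated on assumed constants.)

I began with the partner.

| flask | substrate | partner | protic impurity | free catalyst | remark | time |
|---|---|---|---|---|---|---|
| summer | 0.020 M | 1 equiv (fed, over 1.5 h) | 1.3 mM | 0.05 mol% | run made earlier |  |
| dawn | 0.020 M | 1 equiv (fed, over 1.5 h) | 3 mM | 0.05 mol% | run made earlier |  |
| flask | 0.020 M | 1.00 equiv (fed, over 1.5 h) | 2.00 mM | 0.05 mol% |  | 30 h |

| run | time / h | catalyst intermediate A / % | catalyst intermediate C / % | catalyst intermediate B / % | product / % | substrate / % |
|---|---|---|---|---|---|---|
| summer | 3.00 | 0 | 0.4 | 0 | 20.5 | 80.1 |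
| summer | 6.00 | 0.4 | 0.4 | 0 | 35.4 | 64.8 |
| summer | 15.0 | 0 | 0.1 | 0 | 62.1 | 38.1 |
| summer | 40.0 | 0 | 0.1 | 0 | 88.4 | 11.4 |
| dawn | 5.00 | 0.4 | 0.1 | 0.2 | 30.3 | 69.2 |
| dawn | 12.0 | 0.4 | 0 | 0 | 54.5 | 45.6 |
| dawn | 25.0 | 0.2 | 0.3 | 0 | 75.9 | 23.5 |
| dawn | 40.0 | 0 | 0.1 | 0 | 85.0 | 14.9 |

(each reading ± 0.3 percentage points)

- steps that have been proposed: substrate + free catalyst -> catalyst intermediate A; partner + catalyst intermediate A -> catalyst intermediate B; catalyst intermediate B <-> catalyst intermediate C; catalyst intermediate C <-> free catalyst + product; partner + protic impurity -> quenched reagent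

- the largest share of what was charged as substrate, at 30 h belongs to (catalyst intermediate A / catalyst intermediate B / catalyst intermediate C / substrate / product)
- the largest share itself, whichever of these holds it, in percent of the substrate charged

The proposed steps spend partner one to one on substrate and one to one on protic impurity. So equal charges of substrate and partner are the zero of my scale: with nothing else to take partner, the two run down together. In this flask the protic impurity can claim 10.0% of the partner charge. I called this the quench share, and I took it as the substrate floor, with the partner as limiting reagent. The summer run has 6.50% and the dawn run 15.0%.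

Substrate above the floor I called the gap. In the summer run it fell from 31.6% to 4.90% between 15.0 h and 40.0 h, which is 0.0746 h⁻¹, so I estimated that run's substrate at 30 h as 16.8%. The same reckoning on the dawn run gave 0.0985 h⁻¹ and 20.2%. Placing the flask between them by its quench share gave substrate 18.2% and product 81.8%.

The weak link was dawn's rate: it left 1.9 percentage points above the floor at 40.0 h, but the reading there was 14.9%, against a floor of 15.0%. So I reforged it without a floor, with a steady fractional fall between the dawn readings on either side of 30 h. That gave 20.2%, so I kept my estimate for the flask.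

The forecast, reading a “first-order approach to a floor”, named product at 82%, within 80% to 84%.

The flask gave product at 81.4%.

    substrate + free catalyst → catalyst intermediate A (k = 14000 L mol⁻¹ h⁻¹)
    partner + catalyst intermediate A → catalyst intermediate B (k = 65000 L mol⁻¹ h⁻¹)
    catalyst intermediate B ⇌ catalyst intermediate C (K = 8.50, k = 23000 h⁻¹)
    catalyst intermediate C ⇌ free catalyst + product (K = 0.0110 M, k = 1300 h⁻¹)
    partner + protic impurity → quenched reagent (k = 49.0 L mol⁻¹ h⁻¹)

The flask's substrate at 30 h, 18.6%, stood 8.6 points above the quench share, and partner left was 8.60% of its charge. By 300 h substrate in the flask had reached 9.95%, against a quench share of 10.0%. A neighbour flask with 0.050 M of substrate has a quench share of 4.00%. At 30.0 h it held substrate 10.3%, a gap of 6.3 points, with 6.3% of its partner left.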